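## Retrosynthetic overview

1. Target 16 ⇐ 15 by one fluoride operation: removal of four TIPS groups, loss of the spare vanillyl ether at O4 as a p‑quinone methide, and C2 epimerisation cis → trans.
2. 15 ⇐ Heck coupling of aryl bromide 13 with 2‑methoxy‑4‑vinylphenol (the stilbene is made last).
3. 13 ⇐ symmetric hydrazone 11 by an enantioselective Rh(II) donor/donor‑carbene 1,5‑C–H insertion into one of two identical vanillyl ether arms. This forms the only new ring (the dihydrofuran, C2–C3 bond) and differentiates the two resorcinol oxygens.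
4. 11 ⇐ nitrile 6 + aryl Grignard from 8, then hydrazine; 6 ⇐ double SNAr of 4‑bromo‑2,6‑difluorobenzonitrile with TIPS‑vanillyl alcohol (from vanillin).

Assumption 1: the target SMILES is the 2,3‑trans‑(2S,3S) dihydrobenzofuran; that is what is made.
Assumption 2: Rh2(S‑PTAD)4 is written as the catalyst antipode that gives 3S; if induction is opposite, Rh2(R‑PTAD)4 is used with no other change.

## Route

**Step 1**
Reactants: 1 vanillin; 2 chlorotriisopropylsilane (TIPSCl)
Product: 4 [3‑methoxy‑4‑(triisopropylsilyloxy)phenyl]methanol, via aldehyde 3 (3‑methoxy‑4‑(triisopropylsilyloxy)benzaldehyde, not isolated)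
Conditions: TIPSCl, imidazole, CH2Cl2, rt; then MeOH, NaBH4, 0 °C (one pot)
Reagents that add atoms: TIPSCl, CC(C)[Si](Cl)(C(C)C)C(C)C (NaBH4 adds H only)
Why: Phenol silylation followed by borohydride reduction of the aldehyde; the hindered aryl TIPS ether survives NaBH4/MeOH.

**Step 2**
Reactants: 4 (2.2 equiv); 5 4‑bromo‑2,6‑difluorobenzonitrile
Product: 6 4‑bromo‑2,6‑bis{[3‑methoxy‑4‑(triisopropylsilyloxy)benzyl]oxy}benzonitrile
Conditions: NaH (added to the mixture of 4 and 5), THF, 0 → 45 °C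
Reagents that add atoms: none beyond reactants 4 and 5
Why: Double SNAr (addition–elimination) at the two fluorides ortho to the nitrile; fluoride is the far better leaving group, so the para bromide is kept, and TIPS resists alkoxide silyl transfer.

**Step 3**
Reactants: 7 5‑bromoresorcinol; 2 TIPSCl (2.2 equiv)
Product: 8 1‑bromo‑3,5‑bis(triisopropylsilyloxy)benzene
Conditions: TIPSCl, imidazole, DMF, rt
Reagents that add atoms: TIPSCl, CC(C)[Si](Cl)(C(C)C)C(C)C
Why: Standard phenol silylation; both silyloxy groups are meta to bromine, so the derived aryl‑metal cannot undergo retro‑Brook migration.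

**Step 4**
Reactants: 8 1‑bromo‑3,5‑bis(triisopropylsilyloxy)benzene (converted in situ to its Grignard reagent); 6 the bis(benzyloxy)benzonitrile; 9 hydrazine monohydrate
Product: 11 {4‑bromo‑2,6‑bis[(3‑methoxy‑4‑TIPSO‑benzyl)oxy]phenyl}[3,5‑bis(TIPSO)phenyl]methanone hydrazone, via N–H ketimine 10 (not isolated)
Conditions: 8, Mg, LiCl, THF, 50 °C; then 6, CuBr·SMe2 (5 mol %), THF, 65 °C; MeOH quench; then N2H4·H2O (10 equiv), AcOH (cat.), EtOH, 70 °C (one pot)
Reagents that add atoms: hydrazine, NN; 1‑bromo‑3,5‑bis(triisopropylsilyloxy)benzene (compound 8, source of the aryl group), Brc1cc(O[Si](C(C)C)(C(C)C)C(C)C)cc(O[Si](C(C)C)(C(C)C)C(C)C)c1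
Why: Cu(I)‑promoted Grignard addition to the nitrile stops at the N‑magnesio ketimine (the aryl bromide of 6 does not exchange with ArMgBr); the N–H ketimine then transiminates with hydrazine, losing the nitrile nitrogen as NH3, which is easier than condensing hydrazine with the corresponding 2,6‑disubstituted benzophenone.

**Step 5 (key step)**
Reactants: 11
Product: 13 (2R,3S)‑6‑bromo‑3‑[3,5‑bis(TIPSO)phenyl]‑2‑[3‑methoxy‑4‑(TIPSO)phenyl]‑4‑{[3‑methoxy‑4‑(TIPSO)benzyl]oxy}‑2,3‑dihydrobenzofuran (2,3‑cis), via diaryldiazomethane 12 (not isolated)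
Conditions: activated MnO2 (8 equiv), CH2Cl2, 0 °C → rt, filter; then Rh2(S‑PTAD)4 (1 mol %), CH2Cl2, 0 °C → rt
Reagents that add atoms: none
Why: This is the known enantioselective intramolecular 1,5‑C–H insertion of a donor/donor Rh(II) carbene into a benzylic ether C–H, which gives cis‑2,3‑diaryl‑dihydrobenzofurans; the chiral Rh2 pocket selects the carbene face and one enantiotopic OCH2 hydrogen, setting C3 as S (and C2 cis, R). Either of the two identical arms gives the same product, and the unused arm stays as a protecting group on O4. The 2,6‑disubstituted carbene is an untested extension of this substrate class.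

**Step 6**
Reactants: 13; 14 2‑methoxy‑4‑vinylphenol
Product: 15 4‑[(E)‑2‑{(2R,3S)‑3‑[3,5‑bis(TIPSO)phenyl]‑2‑[3‑methoxy‑4‑(TIPSO)phenyl]‑4‑[(3‑methoxy‑4‑TIPSO‑benzyl)oxy]‑2,3‑dihydrobenzofuran‑6‑yl}vinyl]‑2‑methoxyphenol
Conditions: Pd(OAc)2 (5 mol %), P(o‑tol)3 (12 mol %), Et3N, DMF, 90 °C
Reagents that add atoms: none beyond reactants 13 and 14
Why: Mizoroki–Heck coupling of a 3,5‑dioxygenated aryl bromide with a vinylphenol; syn insertion and syn β‑hydride elimination give the E‑stilbene, and the TIPS ethers, benzylic ethers and both stereocentres are untouched by Et3N at 90 °C.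

**Step 7**
Reactants: 15
Product: 16 bisisorhapontigenin B, (2S,3S)‑trans
Conditions: TBAF (6 equiv), n‑C12H25SH (5 equiv), degassed THF, 0 → 40 °C; AcOH quench
Reagents that add atoms: none
Why: Proposed new method: fluoride removes the four TIPS groups; the 4‑oxidobenzyl ether at O4 then expels the C4 phenoxide by 1,6‑elimination, and the resulting vanillyl p‑quinone methide is trapped by the thiol; the same reversible 1,6‑elimination/5‑exo re‑addition at C2 (now a 4‑oxidobenzyl ether) equilibrates C2 to the more stable trans isomer while C3 (S) is untouched, so any cis/trans mixture from step 5 converges on (2S,3S); the closest known reaction types are self‑immolative p‑hydroxybenzyl ether cleavage and quinone‑methide‑mediated cis → trans epimerisation of 2‑(4‑hydroxyaryl)dihydrobenzofurans.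

## Compound list

1 | vanillin | COc1cc(C=O)ccc1O | starting material
2 | chlorotriisopropylsilane | CC(C)[Si](Cl)(C(C)C)C(C)C | starting material
3 | 3‑methoxy‑4‑(triisopropylsilyloxy)benzaldehyde | O=Cc1ccc(O[Si](C(C)C)(C(C)C)C(C)C)c(OC)c1 | intermediate (not isolated)
4 | [3‑methoxy‑4‑(triisopropylsilyloxy)phenyl]methanol | OCc1ccc(O[Si](C(C)C)(C(C)C)C(C)C)c(OC)c1 | intermediate
5 | 4‑bromo‑2,6‑difluorobenzonitrile | N#Cc1c(F)cc(Br)cc1F | starting material
6 | 4‑bromo‑2,6‑bis{[3‑methoxy‑4‑(TIPSO)benzyl]oxy}benzonitrile | N#Cc1c(OCc2ccc(O[Si](C(C)C)(C(C)C)C(C)C)c(OC)c2)cc(Br)cc1OCc1ccc(O[Si](C(C)C)(C(C)C)C(C)C)c(OC)c1 | intermediate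
7 | 5‑bromoresorcinol | Oc1cc(O)cc(Br)c1 | starting material
8 | 1‑bromo‑3,5‑bis(triisopropylsilyloxy)benzene | Brc1cc(O[Si](C(C)C)(C(C)C)C(C)C)cc(O[Si](C(C)C)(C(C)C)C(C)C)c1 | intermediate
9 | hydrazine (used as monohydrate) | NN | starting material
10 | N–H ketimine of the diaryl ketone | N=C(c1cc(O[Si](C(C)C)(C(C)C)C(C)C)cc(O[Si](C(C)C)(C(C)C)C(C)C)c1)c1c(OCc2ccc(O[Si](C(C)C)(C(C)C)C(C)C)c(OC)c2)cc(Br)cc1OCc1ccc(O[Si](C(C)C)(C(C)C)C(C)C)c(OC)c1 | intermediate (not isolated)
11 | diaryl ketone hydrazone | NN=C(c1cc(O[Si](C(C)C)(C(C)C)C(C)C)cc(O[Si](C(C)C)(C(C)C)C(C)C)c1)c1c(OCc2ccc(O[Si](C(C)C)(C(C)C)C(C)C)c(OC)c2)cc(Br)cc1OCc1ccc(O[Si](C(C)C)(C(C)C)C(C)C)c(OC)c1 | intermediate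
12 | diaryldiazomethane | [N-]=[N+]=C(c1cc(O[Si](C(C)C)(C(C)C)C(C)C)cc(O[Si](C(C)C)(C(C)C)C(C)C)c1)c1c(OCc2ccc(O[Si](C(C)C)(C(C)C)C(C)C)c(OC)c2)cc(Br)cc1OCc1ccc(O[Si](C(C)C)(C(C)C)C(C)C)c(OC)c1 | intermediate (not isolated)
13 | (2R,3S)‑cis‑6‑bromo dihydrobenzofuran | Brc1cc(OCc2ccc(O[Si](C(C)C)(C(C)C)C(C)C)c(OC)c2)c2c(c1)O[C@@H](c1ccc(O[Si](C(C)C)(C(C)C)C(C)C)c(OC)c1)[C@H]2c1cc(O[Si](C(C)C)(C(C)C)C(C)C)cc(O[Si](C(C)C)(C(C)C)C(C)C)c1 | intermediate
14 | 2‑methoxy‑4‑vinylphenol | C=Cc1ccc(O)c(OC)c1 | starting material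
15 | (2R,3S)‑cis stilbene, tetra‑TIPS, O4‑vanillyl ether | COc1cc(/C=C/c2cc(OCc3ccc(O[Si](C(C)C)(C(C)C)C(C)C)c(OC)c3)c3c(c2)O[C@@H](c2ccc(O[Si](C(C)C)(C(C)C)C(C)C)c(OC)c2)[C@H]3c2cc(O[Si](C(C)C)(C(C)C)C(C)C)cc(O[Si](C(C)C)(C(C)C)C(C)C)c2)ccc1O | intermediate
16 | bisisorhapontigenin B, (2S,3S) | COc1cc(/C=C/c2cc(O)c3c(c2)O[C@H](c2ccc(O)c(OC)c2)[C@H]3c2cc(O)cc(O)c2)ccc1O | target

## Summary

Total step count: 7 (steps 1 and 4 are one‑pot, multi‑operation steps; 9 if each operation is counted separately).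
Longest linear sequence: 6 (steps 1, 2, 4, 5, 6, 7, from vanillin).

Steps most likely to fail, with fallbacks:

1. **Step 5** (hindered 2,6‑disubstituted donor/donor carbene; yield or ee at C3 may be low). Fallback: give up catalyst control, run the insertion with achiral Rh2(esp)2 and resolve 13 by preparative chiral SFC. Only C3 needs resolving, because C2 is equilibrated in step 7.
2. **Step 4** (slow Grignard addition to the electron‑rich nitrile, or slow exchange at the hindered ketimine carbon). Fallback: form the N–N bond at nitrogen instead of exchanging at carbon, by trapping the N‑magnesio ketimide with an electrophilic aminating agent (O‑(diphenylphosphinyl)hydroxylamine) to give 11 directly.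
3. **Step 7** (incomplete quinone‑methide loss of the O4 arm, or ring‑opened by‑products under basic fluoride, such as thiol adducts or the triarylethylene from tautomerisation of the C2 quinone methide). Fallback: switch to a cationic, PMB‑type sequence in two steps. Treat 15 with TFA/thioanisole in CH2Cl2 at 0 °C, which cleaves the electron‑rich benzyl ether and epimerises C2 through the benzylic cation; then desilylate with AcOH‑buffered TBAF.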